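**Plan**
- Cuts: first the five O–benzyl bonds. Then, together, the two bonds that tie the central benzene ring (ring B) to its carbon neighbours, aryl C–CH2(pyranone) and aryl C–C(=O), leading back to 3,5-bis(benzyloxy)benzyne 15 and ketone 9. Last the C(=O)–CH2 bond of 9 (aldol, then oxidation), back to aldehyde 4 and methylpyranone 6.
- Enabling feature: on ring B the benzoyl carbon and the pyranonyl-CH2 sit on adjacent ring carbons, with an oxygen on the next carbon beside the acyl-bearing one. The pair C(=O)/CH2 is therefore a ketone ArC(=O)–CH2–pyranone with two aryne carbons slipped into its C–C bond. The CH2 is acidic because it lies between the ketone and C-6 of the 4-alkoxypyran-2-one (a vinylogous β-keto ester).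
- Forward: no ring is built. Ring A (from 5-propylresorcinol) and the pyranone (from triacetic acid lactone) are joined through C(=O)–CH2 (steps 1–5), and the aryne precursor is made from 3,5-bis(benzyloxy)phenol (steps 6–7). Ring B is then inserted between the carbonyl carbon and the CH2 (step 8), and all benzyl ethers are removed (step 9).
- Stereochemistry: the target has no stereocentre; the carbinol centre of 8 is racemic and is erased in step 5.

Key step: step 8

Remark: compounds 1, 5 and 10 are taken as commercially available; benzyl is used for all five hydroxyl groups so that one final operation sets them free.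

**Step 1**
Reactants: 1 5-propylbenzene-1,3-diol
Product: 2 1,3-bis(benzyloxy)-5-propylbenzene
Conditions: BnBr (2.3 equiv), K2CO3, DMF, rt → 60 °C
Reagents that add atoms: benzyl bromide, BrCc1ccccc1
Why: Williamson ether synthesis; both phenoxides should be O-benzylated cleanly.

**Step 2**
Reactants: 2 1,3-bis(benzyloxy)-5-propylbenzene
Product: 4 2,4-bis(benzyloxy)-6-propylbenzaldehyde, via iminium salt 3 (not isolated)
Conditions: POCl3, DMF, 0 → 70 °C; then aq. NaOAc
Reagents that add atoms: N,N-dimethylformamide, CN(C)C=O; water, O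
Why: Vilsmeier–Haack formylation; as with 3,5-dialkoxytoluenes, the chloroiminium ion should attack the ring carbon between the propyl group and one ether (ortho/para to both ethers) in preference to the more shielded carbon between the two ethers, and iminium 3 is hydrolysed on work-up.

**Step 3**
Reactants: 5 4-hydroxy-6-methyl-2H-pyran-2-one
Product: 6 4-(benzyloxy)-6-methyl-2H-pyran-2-one
Conditions: BnBr, K2CO3, DMF, 60 °C
Reagents that add atoms: benzyl bromide, BrCc1ccccc1
Why: O-alkylation of the vinylogous acid at O-4, the usual site for 4-hydroxypyran-2-ones under carbonate conditions.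

**Step 4**
Reactants: 6 4-(benzyloxy)-6-methyl-2H-pyran-2-one; 4 2,4-bis(benzyloxy)-6-propylbenzaldehyde
Product: 8 rac-4-(benzyloxy)-6-{2-[2,4-bis(benzyloxy)-6-propylphenyl]-2-hydroxyethyl}-2H-pyran-2-one, via lithium dienolate 7 (not isolated)
Conditions: LiHMDS (1.1 equiv), THF, −78 °C; then 4, −78 °C; aq. NH4Cl
Reagents that add atoms: none
Why: Lateral (vinylogous) deprotonation of the 6-methyl group followed by aldol addition to the aldehyde; the new carbinol centre is formed without control (racemic) and is removed in step 5.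

**Step 5**
Reactants: 8 rac-4-(benzyloxy)-6-{2-[2,4-bis(benzyloxy)-6-propylphenyl]-2-hydroxyethyl}-2H-pyran-2-one
Product: 9 4-(benzyloxy)-6-{2-[2,4-bis(benzyloxy)-6-propylphenyl]-2-oxoethyl}-2H-pyran-2-one
Conditions: Dess–Martin periodinane, NaHCO3, CH2Cl2, 0 °C → rt
Reagents that add atoms: none
Why: Dess–Martin oxidation of a secondary benzylic alcohol under buffered, non-acidic conditions that should spare the benzyl ethers and the pyranone and avoid dehydration.

**Step 6**
Reactants: 10 3,5-bis(benzyloxy)phenol
Product: 11 3,5-bis(benzyloxy)-2-bromophenol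
Conditions: NBS (1.0 equiv), CH2Cl2, −78 °C → rt
Reagents that add atoms: N-bromosuccinimide, O=C1CCC(=O)N1Br
Why: Electrophilic aromatic bromination; in CH2Cl2 at low temperature the free hydroxyl should direct NBS to its ortho position (two equivalent sites) rather than to the carbon between the two ethers.

**Step 7**
Reactants: 11 3,5-bis(benzyloxy)-2-bromophenol
Product: 14 3,5-bis(benzyloxy)-2-(trimethylsilyl)phenyl trifluoromethanesulfonate, via silyl ether 12 (not isolated), via lithium phenolate 13 (not isolated)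
Conditions: HMDS, THF, 70 °C, then evaporate; n-BuLi, THF, −100 → −80 °C; Tf2O, −100 → −78 °C
Reagents that add atoms: hexamethyldisilazane, C[Si](C)(C)N[Si](C)(C)C; trifluoromethanesulfonic anhydride, O=S(=O)(OS(=O)(=O)C(F)(F)F)C(F)(F)F
Why: Standard entry to Kobayashi aryne precursors: O-silylation, Br/Li exchange, anionic 1,3-O→C silyl shift (retro-Brook rearrangement) to phenolate 13 and O-triflation.

**Step 8**
Reactants: 9 4-(benzyloxy)-6-{2-[2,4-bis(benzyloxy)-6-propylphenyl]-2-oxoethyl}-2H-pyran-2-one; 14 3,5-bis(benzyloxy)-2-(trimethylsilyl)phenyl trifluoromethanesulfonate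
Product: 17 4-(benzyloxy)-6-{3,5-bis(benzyloxy)-2-[2,4-bis(benzyloxy)-6-propylbenzoyl]benzyl}-2H-pyran-2-one, via aryne 15 (not isolated), via benzocyclobutenolate 16 (not isolated)
Conditions: 14 (1.3 equiv), CsF (3 equiv), MeCN (0.1 M), 80 °C
Reagents that add atoms: none
Why: Proposed new method: fluoride sets free aryne 15 from 14 and, acting as a base, the caesium enolate of 9; the enolate carbon should add to the aryne carbon remote from the C-3 benzyloxy group, the aryl anion formed beside that oxygen closes on the ketone to benzocyclobutenolate 16, and 16 opens by retro-aldol-type C–C cleavage to the benzophenone and a pyranonylmethyl carbanion that is protonated by further 9. The closest known reaction type is the aryne acyl-alkylation (C–C σ-bond insertion) of β-keto esters, which is established for 3,5-dialkoxybenzynes; here the ester is replaced by its vinylog, the pyranone. The only ring closed is the temporary four-membered one (4-exo-trig, opened again in the same step), and no stereocentre remains because the two centres of 16 are lost on ring opening. Regioselectivity is needed and should come from the C-3 benzyloxy group, whose inductive effect and distortion of the triple bond direct the nucleophile to the distal carbon, so the acyl group ends beside the oxygen and the pyranonylmethyl group meta to it, as in the target. Chemoselectivity for the central enolate carbon over O-arylation, over C-3/C-5 of the pyranone and over [4+2] addition of the aryne to the pyranone diene should follow from the much faster addition of the anion, helped by slow aryne release and only a small excess of 14. The acyl shift is intramolecular, which is why the tetra-ortho-substituted diaryl ketone, hard to reach by intermolecular acylation, should form here.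

**Step 9**
Reactants: 17 4-(benzyloxy)-6-{3,5-bis(benzyloxy)-2-[2,4-bis(benzyloxy)-6-propylbenzoyl]benzyl}-2H-pyran-2-one
Product: 18 6-[2-(2,4-dihydroxy-6-propylbenzoyl)-3,5-dihydroxybenzyl]-4-hydroxy-2H-pyran-2-one
Conditions: BCl3 (1 M in CH2Cl2, 10 equiv), pentamethylbenzene (15 equiv), CH2Cl2, −78 → −30 °C; MeOH quench, aqueous work-up
Reagents that add atoms: none
Why: BCl3-mediated debenzylation with pentamethylbenzene as a non-basic cation scavenger (Friedel–Crafts trapping of benzyl cations) should cleave the four aryl ethers and the vinylogous-ester ether at low temperature without touching the ketone, the pyranone or the electron-rich rings.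

**Compound list**
1 | 5-propylbenzene-1,3-diol (divarinol) | CCCc1cc(O)cc(O)c1 | starting material
2 | 1,3-bis(benzyloxy)-5-propylbenzene | CCCc1cc(OCc2ccccc2)cc(OCc2ccccc2)c1 | intermediate
3 | [2,4-bis(benzyloxy)-6-propylbenzylidene]dimethyliminium chloride | CCCc1cc(OCc2ccccc2)cc(OCc2ccccc2)c1C=[N+](C)C.[Cl-] | intermediate (not isolated)
4 | 2,4-bis(benzyloxy)-6-propylbenzaldehyde | CCCc1cc(OCc2ccccc2)cc(OCc2ccccc2)c1C=O | intermediate
5 | 4-hydroxy-6-methyl-2H-pyran-2-one (triacetic acid lactone) | Cc1cc(O)cc(=O)o1 | starting material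
6 | 4-(benzyloxy)-6-methyl-2H-pyran-2-one | Cc1cc(OCc2ccccc2)cc(=O)o1 | intermediate
7 | lithium 4-(benzyloxy)-6-methylidene-6H-pyran-2-olate (6 lithiated at the methyl group) | [Li+].[O-]C1=CC(OCc2ccccc2)=CC(=C)O1 | intermediate (not isolated)
8 | rac-4-(benzyloxy)-6-{2-[2,4-bis(benzyloxy)-6-propylphenyl]-2-hydroxyethyl}-2H-pyran-2-one | CCCc1cc(OCc2ccccc2)cc(OCc2ccccc2)c1C(O)Cc1cc(OCc2ccccc2)cc(=O)o1 | intermediate
9 | 4-(benzyloxy)-6-{2-[2,4-bis(benzyloxy)-6-propylphenyl]-2-oxoethyl}-2H-pyran-2-one | CCCc1cc(OCc2ccccc2)cc(OCc2ccccc2)c1C(=O)Cc1cc(OCc2ccccc2)cc(=O)o1 | intermediate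
10 | 3,5-bis(benzyloxy)phenol | Oc1cc(OCc2ccccc2)cc(OCc2ccccc2)c1 | starting material
11 | 3,5-bis(benzyloxy)-2-bromophenol | Oc1cc(OCc2ccccc2)cc(OCc2ccccc2)c1Br | intermediate
12 | [3,5-bis(benzyloxy)-2-bromophenoxy]trimethylsilane | C[Si](C)(C)Oc1cc(OCc2ccccc2)cc(OCc2ccccc2)c1Br | intermediate (not isolated)
13 | lithium 3,5-bis(benzyloxy)-2-(trimethylsilyl)phenolate | [Li+].[O-]c1cc(OCc2ccccc2)cc(OCc2ccccc2)c1[Si](C)(C)C | intermediate (not isolated)
14 | 3,5-bis(benzyloxy)-2-(trimethylsilyl)phenyl trifluoromethanesulfonate | C[Si](C)(C)c1c(OCc2ccccc2)cc(OCc2ccccc2)cc1OS(=O)(=O)C(F)(F)F | intermediate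
15 | 3,5-bis(benzyloxy)benzyne (1,2-didehydro-3,5-bis(benzyloxy)benzene) | C1(OCc2ccccc2)=CC(OCc2ccccc2)=CC#C1 | intermediate (not isolated)
16 | caesium 2,4-bis(benzyloxy)-7-[2,4-bis(benzyloxy)-6-propylphenyl]-8-[4-(benzyloxy)-2-oxo-2H-pyran-6-yl]bicyclo[4.2.0]octa-1,3,5-trien-7-olate (mixture of stereoisomers) | [Cs+].[O-]C1(c3c(OCc4ccccc4)cc(OCc4ccccc4)cc3CCC)C(c3cc(OCc4ccccc4)cc(=O)o3)c2cc(OCc3ccccc3)cc(OCc3ccccc3)c21 | intermediate (not isolated)
17 | 4-(benzyloxy)-6-{3,5-bis(benzyloxy)-2-[2,4-bis(benzyloxy)-6-propylbenzoyl]benzyl}-2H-pyran-2-one | CCCc1cc(OCc2ccccc2)cc(OCc2ccccc2)c1C(=O)c1c(OCc2ccccc2)cc(OCc2ccccc2)cc1Cc1cc(OCc2ccccc2)cc(=O)o1 | intermediate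
18 | 6-[2-(2,4-dihydroxy-6-propylbenzoyl)-3,5-dihydroxybenzyl]-4-hydroxy-2H-pyran-2-one | CCCc1cc(O)cc(O)c1C(=O)c1c(O)cc(O)cc1Cc1cc(O)cc(=O)o1 | target

**Count**
Total steps: 9. Longest linear sequence: 6 steps (1, 2, 4, 5, 8, 9).

**Steps most likely to fail**

Step 8. The aryne may be taken up by the pyranone ring instead of the central enolate carbon (arylation at C-3/C-5, or [4+2] addition with loss of CO2), or the aryl anion may be protonated before the acyl shift. The fallback keeps the aryne insertion but runs it on the substrate class for which it is established, a β-keto ester, and builds the pyranone afterwards; it sets out from 4 and 14 and returns at 18. Addition of the lithium enolate of methyl acetate (LDA, MeOAc, THF, −78 °C) to 4 should give methyl 3-[2,4-bis(benzyloxy)-6-propylphenyl]-3-hydroxypropanoate F1. Dess–Martin oxidation should give the β-keto ester methyl 3-[2,4-bis(benzyloxy)-6-propylphenyl]-3-oxopropanoate F2. Acyl-alkylation of aryne 15 (from 14, CsF, MeCN, 80 °C) should then give methyl {3,5-bis(benzyloxy)-2-[2,4-bis(benzyloxy)-6-propylbenzoyl]phenyl}acetate F3, in which the same aryl–CH2 bond is in place. Saponification (LiOH, THF–H2O) should give {3,5-bis(benzyloxy)-2-[2,4-bis(benzyloxy)-6-propylbenzoyl]phenyl}acetic acid F4, and carbonyldiimidazole the acyl imidazole 2-{3,5-bis(benzyloxy)-2-[2,4-bis(benzyloxy)-6-propylbenzoyl]phenyl}-1-(1H-imidazol-1-yl)ethanone F5. F5 acylates the lithium dienolate of 2,2,6-trimethyl-4H-1,3-dioxin-4-one (LiHMDS, THF, −78 °C, excess) to give 6-(3-{3,5-bis(benzyloxy)-2-[2,4-bis(benzyloxy)-6-propylbenzoyl]phenyl}-2-oxopropyl)-2,2-dimethyl-4H-1,3-dioxin-4-one F6. Heating in toluene (110 °C) expels acetone, and the acylketene should close to 6-{3,5-bis(benzyloxy)-2-[2,4-bis(benzyloxy)-6-propylbenzoyl]benzyl}-4-hydroxy-2H-pyran-2-one F7. Debenzylation under the conditions of step 9 returns to the route at 18. This fallback removes the pyranone from the insertion step but not the steric demand of the acyl shift.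

Step 9. The Lewis acid may promote cyclisation of pyranone C-5 onto the activated diaryl ketone, benzyl cations may escape the scavenger and C-benzylate the electron-rich rings, or the pyranone ether may be cleaved incompletely. The fallback replaces heterolytic cleavage by hydrogenolysis (H2 1 atm, Pd/C, EtOAc–MeOH, rt, stopped once the benzyl ethers are consumed), which forms toluene and no cation or boron chelate. It sets out from 17 and returns at 18; no new compound is made.

Step 4. Addition of the stabilised dienolate to the di-ortho-substituted, electron-rich aldehyde may be slow or reversible, and the electron-rich benzylic carbinol may lose water to the styrylpyranone on work-up or in step 5. The fallback forms the same C–C bond at the ketone oxidation level by Claisen-type acylation, which is irreversible because the product is deprotonated as it forms; it sets out from 4 and 6 and returns at 9, by-passing 8 and step 5. Pinnick oxidation of 4 (NaClO2, NaH2PO4, 2-methyl-2-butene, t-BuOH–H2O) should give 2,4-bis(benzyloxy)-6-propylbenzoic acid F8. Oxalyl chloride with catalytic DMF should give 2,4-bis(benzyloxy)-6-propylbenzoyl chloride F9. F9 is added to two equivalents of lithium dienolate 7 (from 6, LiHMDS, THF, −78 °C) to give 9.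

**Further compounds**
F1 | step 8 | methyl 3-[2,4-bis(benzyloxy)-6-propylphenyl]-3-hydroxypropanoate (racemic) | CCCc1cc(OCc2ccccc2)cc(OCc2ccccc2)c1C(O)CC(=O)OC
F2 | step 8 | methyl 3-[2,4-bis(benzyloxy)-6-propylphenyl]-3-oxopropanoate | CCCc1cc(OCc2ccccc2)cc(OCc2ccccc2)c1C(=O)CC(=O)OC
F3 | step 8 | methyl {3,5-bis(benzyloxy)-2-[2,4-bis(benzyloxy)-6-propylbenzoyl]phenyl}acetate | CCCc1cc(OCc2ccccc2)cc(OCc2ccccc2)c1C(=O)c1c(OCc2ccccc2)cc(OCc2ccccc2)cc1CC(=O)OC
F4 | step 8 | {3,5-bis(benzyloxy)-2-[2,4-bis(benzyloxy)-6-propylbenzoyl]phenyl}acetic acid | CCCc1cc(OCc2ccccc2)cc(OCc2ccccc2)c1C(=O)c1c(OCc2ccccc2)cc(OCc2ccccc2)cc1CC(=O)O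
F5 | step 8 | 2-{3,5-bis(benzyloxy)-2-[2,4-bis(benzyloxy)-6-propylbenzoyl]phenyl}-1-(1H-imidazol-1-yl)ethanone | CCCc1cc(OCc2ccccc2)cc(OCc2ccccc2)c1C(=O)c1c(OCc2ccccc2)cc(OCc2ccccc2)cc1CC(=O)n1ccnc1
F6 | step 8 | 6-(3-{3,5-bis(benzyloxy)-2-[2,4-bis(benzyloxy)-6-propylbenzoyl]phenyl}-2-oxopropyl)-2,2-dimethyl-4H-1,3-dioxin-4-one | CCCc1cc(OCc2ccccc2)cc(OCc2ccccc2)c1C(=O)c1c(OCc2ccccc2)cc(OCc2ccccc2)cc1CC(=O)CC1=CC(=O)OC(C)(C)O1
F7 | step 8 | 6-{3,5-bis(benzyloxy)-2-[2,4-bis(benzyloxy)-6-propylbenzoyl]benzyl}-4-hydroxy-2H-pyran-2-one | CCCc1cc(OCc2ccccc2)cc(OCc2ccccc2)c1C(=O)c1c(OCc2ccccc2)cc(OCc2ccccc2)cc1Cc1cc(O)cc(=O)o1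
F0 | step 9 | none | none
F8 | step 4 | 2,4-bis(benzyloxy)-6-propylbenzoic acid | CCCc1cc(OCc2ccccc2)cc(OCc2ccccc2)c1C(=O)O
F9 | step 4 | 2,4-bis(benzyloxy)-6-propylbenzoyl chloride | CCCc1cc(OCc2ccccc2)cc(OCc2ccccc2)c1C(=O)Cl
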